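**Retrosynthetic overview**

- The strategy rests on the pyrrole C2: it is a single ester-bearing carbon between N1 and C3, while N1–C5–C4–C3 is a contiguous four-atom chain that carries both 5-bromoindol-3-yl groups on C3 and C4.
- The C2–C3 and N1–C2 bonds are cut together: a formal [4+1] annulation of an N-tosyl 1-azadiene (N1, C5, C4, C3) with an ester-stabilised dimethylsulfonium ylide (C2) builds the pyrrole ring, the only ring formed, as a trans-2,3-dihydropyrrole.
- The azadiene comes from (E)-2,3-bis(5-bromo-1-tosylindol-3-yl)propenal and tosylamide; the enal comes from an aldol condensation of N-tosylated methyl 5-bromoindol-3-ylacetate with N-tosylated 5-bromoindole-3-carbaldehyde, then ester reduction and allylic oxidation.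
- End game: base-induced loss of toluenesulfinate from N1 aromatises the ring without an oxidant, and methanolysis removes the two indole N-tosyl groups.

Key step: step 9

Remark: the target has no stereocentre; the two centres made in the key step are transient, so the dihydropyrrole is carried as a racemate. The sulfonium salt is made in one step from bulk chemicals rather than assumed to be purchasable.

**Route**

Step 1
Reactants: 1 5-bromoindole-3-acetic acid
Product: 2 methyl (5-bromo-1H-indol-3-yl)acetate
Conditions: MeOH, H2SO4 (cat.), reflux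
Reagents that add atoms: methanol, CO
Why: Fischer esterification in excess methanol should convert the acid to its methyl ester without touching the indole or the aryl bromide.

Step 2
Reactants: 2 methyl (5-bromo-1H-indol-3-yl)acetate
Product: 3 methyl (5-bromo-1-tosyl-1H-indol-3-yl)acetate
Conditions: NaH (1.05 equiv), THF, 0 °C; TsCl, 0 °C → rt
Reagents that add atoms: p-toluenesulfonyl chloride, Cc1ccc(cc1)S(Cl)(=O)=O
Why: N-sulfonylation of the indolide, formed selectively because N–H is the most acidic site toward one equivalent of NaH; the sulfonyl group is needed later to damp indole donation into the azadiene.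

Step 3
Reactants: 4 5-bromoindole-3-carbaldehyde
Product: 5 5-bromo-1-tosyl-1H-indole-3-carbaldehyde
Conditions: TsCl, Et3N, DMAP (cat.), CH2Cl2, rt
Reagents that add atoms: p-toluenesulfonyl chloride, Cc1ccc(cc1)S(Cl)(=O)=O
Why: The 3-formyl group acidifies N–H, so DMAP-catalysed N-sulfonylation with an amine base suffices, and it turns the vinylogous formamide into a properly electrophilic aldehyde.

Step 4
Reactants: 3 methyl (5-bromo-1-tosyl-1H-indol-3-yl)acetate; 5 5-bromo-1-tosyl-1H-indole-3-carbaldehyde
Product: 8 methyl (E)-2,3-bis(5-bromo-1-tosyl-1H-indol-3-yl)acrylate, via lithium aldolate 6 (not isolated), via β-acetoxy ester 7 (not isolated)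
Conditions: LiN(SiMe3)2 (1.05 equiv), THF, −78 °C; 5; Ac2O, −78 °C → rt; DBU, rt
Reagents that add atoms: none
Why: Aldol condensation run as directed lithium-enolate addition, O-acetylation of the aldolate and E1cB elimination with DBU should give the thermodynamically preferred E-acrylate (ester trans to the β-indolyl group), the non-nucleophilic bases sparing the N-sulfonyl groups and aryl bromides.

Step 5
Reactants: 8 methyl (E)-2,3-bis(5-bromo-1-tosyl-1H-indol-3-yl)acrylate
Product: 9 (E)-2,3-bis(5-bromo-1-tosyl-1H-indol-3-yl)prop-2-en-1-ol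
Conditions: i-Bu2AlH (2.5 equiv), CH2Cl2, −78 → 0 °C; aq. KNaC4H4O6 work-up
Reagents that add atoms: none
Why: 1,2-Reduction of a conjugated ester by i-Bu2AlH should give the allylic alcohol at low temperature with alkene geometry, sulfonamides and aryl bromides unchanged.

Step 6
Reactants: 9 (E)-2,3-bis(5-bromo-1-tosyl-1H-indol-3-yl)prop-2-en-1-ol
Product: 10 (E)-2,3-bis(5-bromo-1-tosyl-1H-indol-3-yl)acrylaldehyde
Conditions: MnO2 (activated, excess), CH2Cl2, rt
Reagents that add atoms: none
Why: Allylic oxidation with MnO2 is selective for the allylic alcohol and stops at the enal, whose E isomer (indoles cis, formyl trans to the β-indolyl group) is the stable one.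

Step 7
Reactants: 10 (E)-2,3-bis(5-bromo-1-tosyl-1H-indol-3-yl)acrylaldehyde; 11 p-toluenesulfonamide
Product: 12 N-[(1E,2E)-2,3-bis(5-bromo-1-tosyl-1H-indol-3-yl)prop-2-en-1-ylidene]-4-methylbenzenesulfonamide
Conditions: TiCl4 (0.55 equiv), Et3N (2.5 equiv), CH2Cl2, 0 °C → rt; filtration, crystallisation, no chromatography
Reagents that add atoms: none
Why: N-Sulfonyl imine formation in which TiCl4 is both Lewis acid and water scavenger should condense the weakly nucleophilic sulfonamide with the aldehyde to the E-aldimine, which is handled dry because it hydrolyses easily.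

Step 8
Reactants: 13 methyl bromoacetate
Product: 14 (2-methoxy-2-oxoethyl)dimethylsulfonium bromide
Conditions: Me2S, acetone, rt
Reagents that add atoms: dimethyl sulfide, CSC
Why: SN2 S-alkylation of dimethyl sulfide by the α-bromo ester should give the sulfonium salt, which crystallises from acetone.

Step 9
Reactants: 12 N-[(1E,2E)-2,3-bis(5-bromo-1-tosyl-1H-indol-3-yl)prop-2-en-1-ylidene]-4-methylbenzenesulfonamide; 14 (2-methoxy-2-oxoethyl)dimethylsulfonium bromide
Product: 17 methyl trans-3,4-bis(5-bromo-1-tosyl-1H-indol-3-yl)-1-tosyl-2,3-dihydro-1H-pyrrole-2-carboxylate (racemic), via methyl (dimethylsulfuranylidene)acetate 15 (not isolated), via sulfonium aza-enolate betaine 16 (not isolated)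
Conditions: Cs2CO3 (1.5 equiv, anhydrous), MeCN, 0 °C → rt
Reagents that add atoms: none
Why: Cs2CO3 deprotonates 14 to ylide 15, whose carbon adds to the β-carbon of the s-cis azadiene (C2–C3 bond) to give betaine 16, and the sulfonamide nitrogen then displaces dimethyl sulfide from the former ylide carbon (N1–C2 bond). The closest known reaction type is the formal [4+1] annulation of carbonyl-stabilised sulfur ylides with N-sulfonyl α,β-unsaturated imines to 2-pyrrolines, a Michael-initiated ring closure. The one ring formed, the 2,3-dihydropyrrole, closes in a 5-exo-tet mode. C2 and C3 should come out trans because the ester and the C3 indolyl group avoid each other in the SN2 transition state and C2 can epimerise under the base to the same isomer; both centres are erased in step 10. The step needs 1,4- over 1,2-addition and N- over C-alkylation: addition of the stabilised ylide at the imine carbon is reversible and its three-membered closure slow, the (2E) geometry puts only hydrogen cis to the imine so the s-cis conformer is accessible, and the indole N-sulfonyl groups keep the β-carbon electrophilic while the charge in 16 sits mainly on the sulfonamide nitrogen.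

Step 10
Reactants: 17 methyl trans-3,4-bis(5-bromo-1-tosyl-1H-indol-3-yl)-1-tosyl-2,3-dihydro-1H-pyrrole-2-carboxylate
Product: 19 methyl 3,4-bis(5-bromo-1-tosyl-1H-indol-3-yl)-1H-pyrrole-2-carboxylate, via 3H-pyrrole tautomer 18 (not isolated)
Conditions: DBU (2 equiv), MeCN, rt → 50 °C
Reagents that add atoms: none
Why: E1cB elimination: DBU removes the C2 proton α to the ester, the enolate expels p-toluenesulfinate from N1, and the resulting 3H-pyrrole tautomerises to the aromatic ring, while the indole sulfonamides, which lack such a proton, stay; any material already aromatised under the carbonate of step 9 converges here.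

Step 11
Reactants: 19 methyl 3,4-bis(5-bromo-1-tosyl-1H-indol-3-yl)-1H-pyrrole-2-carboxylate
Product: 20 methyl 3,4-bis(5-bromo-1H-indol-3-yl)-1H-pyrrole-2-carboxylate (target)
Conditions: Cs2CO3 (6 equiv), THF/MeOH 2:1, rt → 50 °C
Reagents that add atoms: none
Why: Sulfonamide methanolysis: methoxide attacks sulfur of the N-sulfonyl indoles and releases the indolide leaving groups, the methyl ester can only exchange degenerately with methanol, and the aryl bromides are inert.

**Compound list**

1 | 5-bromoindole-3-acetic acid | OC(=O)Cc1c[nH]c2ccc(Br)cc12 | starting material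
2 | methyl (5-bromo-1H-indol-3-yl)acetate | COC(=O)Cc1c[nH]c2ccc(Br)cc12 | intermediate
3 | methyl (5-bromo-1-tosyl-1H-indol-3-yl)acetate | COC(=O)Cc1cn(S(=O)(=O)c2ccc(C)cc2)c2ccc(Br)cc12 | intermediate
4 | 5-bromoindole-3-carbaldehyde | O=Cc1c[nH]c2ccc(Br)cc12 | starting material
5 | 5-bromo-1-tosyl-1H-indole-3-carbaldehyde | O=Cc1cn(S(=O)(=O)c2ccc(C)cc2)c2ccc(Br)cc12 | intermediate
6 | lithium aldolate of 3 and 5 (diastereomer mixture, not isolated) | COC(=O)C(c1cn(S(=O)(=O)c2ccc(C)cc2)c2ccc(Br)cc12)C([O-])c1cn(S(=O)(=O)c2ccc(C)cc2)c2ccc(Br)cc12.[Li+] | intermediate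
7 | methyl 3-acetoxy-2,3-bis(5-bromo-1-tosyl-1H-indol-3-yl)propanoate (diastereomer mixture, not isolated) | COC(=O)C(c1cn(S(=O)(=O)c2ccc(C)cc2)c2ccc(Br)cc12)C(OC(C)=O)c1cn(S(=O)(=O)c2ccc(C)cc2)c2ccc(Br)cc12 | intermediate
8 | methyl (E)-2,3-bis(5-bromo-1-tosyl-1H-indol-3-yl)acrylate | COC(=O)/C(c1cn(S(=O)(=O)c2ccc(C)cc2)c2ccc(Br)cc12)=C/c1cn(S(=O)(=O)c2ccc(C)cc2)c2ccc(Br)cc12 | intermediate
9 | (E)-2,3-bis(5-bromo-1-tosyl-1H-indol-3-yl)prop-2-en-1-ol | OC/C(c1cn(S(=O)(=O)c2ccc(C)cc2)c2ccc(Br)cc12)=C/c1cn(S(=O)(=O)c2ccc(C)cc2)c2ccc(Br)cc12 | intermediate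
10 | (E)-2,3-bis(5-bromo-1-tosyl-1H-indol-3-yl)acrylaldehyde | O=C/C(c1cn(S(=O)(=O)c2ccc(C)cc2)c2ccc(Br)cc12)=C/c1cn(S(=O)(=O)c2ccc(C)cc2)c2ccc(Br)cc12 | intermediate
11 | p-toluenesulfonamide | Cc1ccc(cc1)S(N)(=O)=O | starting material
12 | N-[(1E,2E)-2,3-bis(5-bromo-1-tosyl-1H-indol-3-yl)prop-2-en-1-ylidene]-4-methylbenzenesulfonamide | Cc1ccc(cc1)S(=O)(=O)/N=C/C(c1cn(S(=O)(=O)c2ccc(C)cc2)c2ccc(Br)cc12)=C/c1cn(S(=O)(=O)c2ccc(C)cc2)c2ccc(Br)cc12 | intermediate
13 | methyl bromoacetate | COC(=O)CBr | starting material
14 | (2-methoxy-2-oxoethyl)dimethylsulfonium bromide | COC(=O)C[S+](C)C.[Br-] | intermediate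
15 | methyl (dimethylsulfuranylidene)acetate (not isolated) | COC(=O)[CH-][S+](C)C | intermediate
16 | sulfonium aza-enolate betaine from conjugate addition of 15 to 12 (not isolated) | COC(=O)C([S+](C)C)C(c1cn(S(=O)(=O)c2ccc(C)cc2)c2ccc(Br)cc12)C(c1cn(S(=O)(=O)c2ccc(C)cc2)c2ccc(Br)cc12)=C[N-]S(=O)(=O)c1ccc(C)cc1 | intermediate
17 | methyl trans-3,4-bis(5-bromo-1-tosyl-1H-indol-3-yl)-1-tosyl-2,3-dihydro-1H-pyrrole-2-carboxylate (racemic, one enantiomer drawn) | COC(=O)[C@@H]1[C@@H](c2cn(S(=O)(=O)c3ccc(C)cc3)c3ccc(Br)cc23)C(c2cn(S(=O)(=O)c3ccc(C)cc3)c3ccc(Br)cc23)=CN1S(=O)(=O)c1ccc(C)cc1 | intermediate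
18 | methyl 3,4-bis(5-bromo-1-tosyl-1H-indol-3-yl)-3H-pyrrole-2-carboxylate (not isolated) | COC(=O)C1=NC=C(c2cn(S(=O)(=O)c3ccc(C)cc3)c3ccc(Br)cc23)C1c1cn(S(=O)(=O)c2ccc(C)cc2)c2ccc(Br)cc12 | intermediate
19 | methyl 3,4-bis(5-bromo-1-tosyl-1H-indol-3-yl)-1H-pyrrole-2-carboxylate | COC(=O)c1[nH]cc(-c2cn(S(=O)(=O)c3ccc(C)cc3)c3ccc(Br)cc23)c1-c1cn(S(=O)(=O)c2ccc(C)cc2)c2ccc(Br)cc12 | intermediate
20 | methyl 3,4-bis(5-bromo-1H-indol-3-yl)-1H-pyrrole-2-carboxylate | COC(=O)c1[nH]cc(-c2c[nH]c3ccc(Br)cc23)c1-c1c[nH]c2ccc(Br)cc12 | target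

**Step count**

Total steps: 11. Longest linear sequence: 9 (steps 1, 2, 4, 5, 6, 7, 9, 10, 11).

**Steps most likely to fail, with fallbacks**

Step 9 (key annulation). Three processes could divert it:
- addition of the ylide at the imine carbon followed by three-membered closure to an aziridine;
- closure of the betaine through carbon to a cyclopropane instead of through nitrogen;
- a sluggish conjugate addition, because two indolyl groups lower the electrophilicity of the β-carbon and leave time for hydrolysis of the imine.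

Fallback: set out from enal 10 and change the ring-forming event to a pericyclic closure. Condensation of 10 with glycine methyl ester hydrochloride in pyridine over 4 Å molecular sieves with heating should give methyl N-[(1E,2E)-2,3-bis(5-bromo-1-tosyl-1H-indol-3-yl)prop-2-en-1-ylidene]glycinate F1. Under the same basic conditions its 2-azapentadienyl anion should undergo 1,5-electrocyclisation (six electrons), forming the C2–C3 bond, to give methyl 3,4-bis(5-bromo-1-tosyl-1H-indol-3-yl)-3,4-dihydro-2H-pyrrole-2-carboxylate F2. Dehydrogenation of F2 with DDQ in toluene at rt should give 19, where the route is rejoined before step 11. This path needs no N-sulfonyl imine and so also bypasses step 7.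

Step 7 (sulfonyl imine formation). The condensation could stall at a hindered, conjugatively deactivated formyl group, and the product could revert by hydrolysis during aqueous work-up.

Fallback: set out from 10 and 11 and form the C=N bond by a water-free metathesis. Heating 11 with SOCl2 should give N-sulfinyl-4-methylbenzenesulfonamide F3. Reaction of F3 with 10 in toluene at 80–110 °C (AlCl3 catalysis if needed) should proceed by [2+2] addition and cycloreversion with loss of sulfur dioxide (Kresze reaction) to give 12, which is filtered and used directly in step 9.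

Step 4 (aldol condensation). Retro-aldol cleavage before the aldolate is acetylated, attack of base on an N-sulfonyl group, or elimination to the wrong alkene geometry could erode the step.

Fallback: set out from 3 and 5 and use a Perkin condensation under thermodynamic control. Saponification of 3 with LiOH in THF/H2O at rt should give (5-bromo-1-tosyl-1H-indol-3-yl)acetic acid F4. Heating F4 with 5 in Ac2O/Et3N at about 110 °C should give (E)-2,3-bis(5-bromo-1-tosyl-1H-indol-3-yl)acrylic acid F5 through the mixed anhydride. O-Methylation of F5 with MeI and K2CO3 in DMF should return the route to 8.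

**Further compounds**

F1 | step 9 | methyl N-[(1E,2E)-2,3-bis(5-bromo-1-tosyl-1H-indol-3-yl)prop-2-en-1-ylidene]glycinate | COC(=O)C/N=C/C(c1cn(S(=O)(=O)c2ccc(C)cc2)c2ccc(Br)cc12)=C/c1cn(S(=O)(=O)c2ccc(C)cc2)c2ccc(Br)cc12
F2 | step 9 | methyl 3,4-bis(5-bromo-1-tosyl-1H-indol-3-yl)-3,4-dihydro-2H-pyrrole-2-carboxylate (diastereomer mixture) | COC(=O)C1N=CC(c2cn(S(=O)(=O)c3ccc(C)cc3)c3ccc(Br)cc23)C1c1cn(S(=O)(=O)c2ccc(C)cc2)c2ccc(Br)cc12
F3 | step 7 | N-sulfinyl-4-methylbenzenesulfonamide | Cc1ccc(cc1)S(=O)(=O)N=S=O
F4 | step 4 | (5-bromo-1-tosyl-1H-indol-3-yl)acetic acid | OC(=O)Cc1cn(S(=O)(=O)c2ccc(C)cc2)c2ccc(Br)cc12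
F5 | step 4 | (E)-2,3-bis(5-bromo-1-tosyl-1H-indol-3-yl)acrylic acid | OC(=O)/C(c1cn(S(=O)(=O)c2ccc(C)cc2)c2ccc(Br)cc12)=C/c1cn(S(=O)(=O)c2ccc(C)cc2)c2ccc(Br)cc12
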